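## Analysis of the target

The target 19 is built from two benzo-fused oxygen heterocycles, a 2,2-dimethylchroman (aromatic ring A, pyran ring B) and a 2,3-dihydrobenzofuran (aromatic ring C, furan ring D), joined from C6 of the chroman to C5 of the benzofuran by a three-carbon β-hydroxy ketone chain. It has two stereocenters, the benzylic carbinol carbon of the chain and C2 of ring D, which carries the 2-hydroxypropan-2-yl group; both are S. They lie seven bonds apart across the planar ring C, so neither can direct the other and each has to be set on its own with absolute control. The chain is the fragile part: the β-hydroxy ketone can undergo retro-aldol cleavage or lose water, after which the C6 phenol would add to the resulting enone, and the carbinol is also a para-alkoxybenzylic alcohol that ionises in acid and is open to hydrogenolysis. The tertiary alcohol and the two electron-rich arenes restrict the use of strong acids and electrophiles. The difficulty is to place an acyl group at C5 only, next to a phenol, with the β-oxygen and its configuration intact. The strategy rests on the ketone carbon, which has no substituent of its own and sits between C5 of ring C and a CH2 group whose neighbour bears oxygen. Such a carbon can come from carbon monoxide 16 if the CH2 group reacts as a radical, because a β-oxygenated alkyl radical keeps its oxygen where a β-oxygenated alkylmetal would eliminate it.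

## Retrosynthetic reasoning

The last operations are kept for the two hydroxyl groups that cannot be carried free. Target 19 is traced back to the silyl ether 18 and this to the benzyl ether 17. The benzyl group is removed first, by hydrogenolysis, while the benzylic carbinol is still silylated and so is not itself a substrate for hydrogenolysis. The silyl ether is cleaved last under buffered acidic fluoride, the conditions the β-hydroxy ketone tolerates best. The tertiary alcohol needs no protection at any stage.

The two bonds to the ketone carbon of 17 are cut together, which gives the primary iodide 6, carbon monoxide 16 and the arylboronic acid 15. This cut avoids any enolate or acyl anion chemistry next to the β-oxygen, divides the molecule into two halves of similar size with one stereocenter each, and fixes the acyl group at C5 through the position of boron. Cutting the bond between CH2 and the carbinol carbon instead would create the carbinol stereocenter during the coupling from a methyl ketone, where control is weak. The forward reaction has to turn the C–I bond into a radical, let it take up 16 before anything else happens to it, and hand the acyl group to the aryl group of 15 through palladium. The phenol of 15 is benzylated so that it cannot capture the acylpalladium as an ester. The carbinol of 6 is silylated so that no alkoxide can displace the iodide.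

Iodide 6 goes back to the chloride 5 by halide exchange and to the chlorohydrin 4 by removal of the silyl group. The stereocenter of 4 is traced to the prochiral ketone 3. Chlorine is chosen because α-chloro aryl ketones are good substrates for asymmetric transfer hydrogenation, whereas α-iodo ketones are not. Ketone 3 is cut at the aryl–carbonyl bond into 2,2-dimethylchroman 1 and chloroacetyl chloride 2; the ring oxygen of 1 directs acylation to C6, para to itself, which is the position required.

The C–B bond of 15 is traced to the C–Br bond of 12 and this to a C–H bond of 11. C5 of 11 is ortho to the benzyloxy group and para to O1, so electrophilic bromination marks exactly the carbon that will carry the ketone. Halogen–lithium exchange and borylation then transfer that regiochemistry to boron.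

The tertiary alcohol of 11 is taken back to the isopropenyl group of 10 by Markovnikov hydration. Ring D of 10 is opened at C3a–C3 and O1–C2, which leads to the bromophenol 8 and isoprene 9. The forward step is a palladium-catalysed heteroannulation in which a chiral ligand sets C2, and 9 supplies C2, C3 and the three side-chain carbons of ring D in one step. Bromophenol 8 comes from 4-bromoresorcinol 7 by benzylation of the hydroxyl remote from bromine. This leaves the hydroxyl next to bromine free for the annulation and installs the phenol protection that the key step needs later.

## Alternatives that were turned down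

Alternative 1: The disconnection is the C7a–O1 bond of ring D in the benzofuran half. It leads to the diol A2, (S)-1-[4-(benzyloxy)phenyl]-3-methylbutane-2,3-diol, obtainable from L-tyrosine A3 by O-benzylation, diazotisation with retention, esterification and double methyl addition. In the forward key step the secondary hydroxyl of A2 would bind divalent palladium and direct C–H palladation to one of the two equivalent positions ortho to the CH2 group. Oxidation to tetravalent palladium by a trivalent iodine oxidant and C–O reductive elimination would then close ring D and give A1, (S)-6-benzyloxy-2-(2-hydroxypropan-2-yl)-2,3-dihydrobenzofuran, which is the same compound as 11.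
- For it: C2 is taken from the chiral pool at full enantiopurity without a chiral catalyst, the para oxygen of A3 ends up at C6 by construction, and the C–H step raises no regiochemical question.
- Against it: hydroxyl-directed C–H/C–O cyclisations of this kind are established for tertiary alcohols. A secondary alkoxide on divalent palladium has a β-hydrogen and should be oxidised at the carbinol. The vicinal diol invites glycol cleavage by the same oxidant. The tertiary hydroxyl can also direct palladation, towards a six-membered ring. The step also furnishes only a fragment, so bromination, borylation and the union of the two halves remain.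
- Comparison: on the certainty of the configuration at C2 this alternative is stronger, since the chosen route relies on ligand control in step 6. The chosen route reaches the same compound 11 in three precedented steps from 7, against about five ending in a cyclisation without precedent, and it spends its one risky step on the bond construction that matters most.

Alternative 2: The disconnection is C3a–C3 and O1–C2 of ring D, made last on the complete chain. The precursors are the bromoresorcinol ketone A5, (S)-1-(5-bromo-2,4-dihydroxyphenyl)-3-[(tert-butyldimethylsilyl)oxy]-3-(2,2-dimethylchroman-6-yl)propan-1-one, and isoprene 9. The forward key step is the chiral palladium-catalysed heteroannulation of step 6, run on A5, to give the isopropenyl ketone A4.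
- For it: the annulation is as well precedented as in the chosen route, and A5 belongs to the bromo hydroxy aryl ketone class for which it is best known. C2 is introduced late and need not be carried. The C6 hydroxyl is tied up in a hydrogen bond to the ketone and needs no protection.
- Against it: A5 is a β-silyloxy ketone with a free ortho phenol, and the base and heat of the annulation invite β-elimination of the silyloxy group followed by oxa-Michael closure through that phenol. The hard bonds of the target, those to the ketone carbon, are not made by this key step and would have to be formed earlier on a bromoresorcinol that needs its own protection. The isopropenyl group of A4 must still be hydrated at the very end next to an aryl ketone and a phenol. Imperfect enantiocontrol would show up as diastereomers of an advanced intermediate.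
- Comparison: it is equal on the precedent of the ring-forming step and better in leaving the phenol unprotected. The chosen route runs the same annulation on the cheap and robust phenol 8, where base and heat can harm nothing, and makes both ketone bonds in its key step.

Alternative 3: The disconnection is ring C itself, at C5–C6 and C3a–C4. The precursors are the diene A7, (S)-5-[2,2-bis(trimethylsilyloxy)vinyl]-2-[2-(triethylsilyloxy)propan-2-yl]-2,3-dihydrofuran, and the ynone A8, (S)-5-[(tert-butyldimethylsilyl)oxy]-5-(2,2-dimethylchroman-6-yl)pent-1-yn-3-one. The forward key step is a [4+2] cycloaddition of the 1,1,3-trioxygenated diene A7 with the terminal ynone A8. The ring carbon of the dihydrofuran adds to the alkyne terminus and the ketene acetal carbon to the carbon next to the carbonyl; elimination of one silyloxy group then aromatises ring C and gives the bis-silyl ether A6.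
- For it: the positions of the C6 hydroxyl and the C5 acyl group follow from the polarity of the two partners and not from substitution selectivity on an arene. The phenol emerges free and hydrogen-bonded, which saves one protecting group and its removal. The union is convergent.
- Against it: A7 is at once a cyclic enol ether and a ketene bis-silyl acetal, is hydrolytically fragile, and would need a multistep enantioselective preparation of its own. A8 is a β-silyloxy ynone that eliminates easily, accepts nucleophiles in conjugate fashion, and would require a separate asymmetric aldol-type step. The cycloaddition has to win against Mukaiyama–Michael addition and silyl transfer between the partners.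
- Comparison: it is stronger than the chosen route in regiochemical certainty at ring C and in protecting-group economy, weaker in the stability of its building blocks, and clearly longer. The chosen route keeps ring C intact throughout, handles only bench-stable aromatic intermediates, and uses a catalytic reaction with close precedent for its one demanding step.

Key step: step 10

Assumption: in step 6 the antipode of the sulfinamide-phosphine ligand that places C2 in the S configuration is meant; both antipodes are made from the corresponding tert-butanesulfinamide, and the assignment would be confirmed on 11.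

## Route

Step 1
Reactants: 1 2,2-dimethylchroman; 2 chloroacetyl chloride
Product: 3 2-chloro-1-(2,2-dimethylchroman-6-yl)ethan-1-one
Conditions: AlCl3 (1.2 equiv), CH2Cl2, −10 → 0 °C
Reagents that add atoms: none
Why: Friedel–Crafts acylation; the ring oxygen directs the acylium ion para to itself, to C6, the ortho position C8 being the slower site, and the low temperature should keep the tertiary aryl ether of ring B intact.

Step 2
Reactants: 3 2-chloro-1-(2,2-dimethylchroman-6-yl)ethan-1-one
Product: 4 (R)-2-chloro-1-(2,2-dimethylchroman-6-yl)ethan-1-ol
Conditions: Cp*RhCl[(S,S)-TsDPEN] (0.5 mol %), HCO2H/Et3N (5:2), EtOAc, rt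
Reagents that add atoms: none
Why: Noyori–Ikariya asymmetric transfer hydrogenation; hydride and proton are delivered through the outer-sphere six-membered transition state with the aryl group held against the Cp* ligand, so the (S,S)-ligand should give the alcohol of the same spatial sense as (S)-1-phenylethanol, which is named R here because CH2Cl outranks the aryl group. α-Chloro aryl ketones are a standard substrate class and the medium is too weakly basic to close the chlorohydrin to an epoxide.

Step 3
Reactants: 4 (R)-2-chloro-1-(2,2-dimethylchroman-6-yl)ethan-1-ol
Product: 5 (R)-tert-butyl[2-chloro-1-(2,2-dimethylchroman-6-yl)ethoxy]dimethylsilane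
Conditions: TBSCl (1.3 equiv), imidazole (2.5 equiv), DMF, rt
Reagents that add atoms: tert-butyldimethylsilyl chloride (TBSCl), CC(C)(C)[Si](C)(C)Cl
Why: Standard silylation of a secondary alcohol; imidazole is not basic enough to form the epoxide, and the C–O bond of the stereocenter is not touched.

Step 4
Reactants: 5 (R)-tert-butyl[2-chloro-1-(2,2-dimethylchroman-6-yl)ethoxy]dimethylsilane
Product: 6 (R)-tert-butyl[1-(2,2-dimethylchroman-6-yl)-2-iodoethoxy]dimethylsilane
Conditions: NaI (5 equiv), NaHCO3 (cat.), 2-butanone, reflux, dark
Reagents that add atoms: sodium iodide, [Na+].[I-]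
Why: Finkelstein exchange by SN2 at the primary carbon, driven by precipitation of NaCl; the β-oxygen and the branching slow the displacement, hence the higher-boiling ketone solvent and excess iodide. The stereocenter is not the reacting carbon.

Step 5
Reactants: 7 4-bromoresorcinol
Product: 8 5-(benzyloxy)-2-bromophenol
Conditions: BnBr (1.0 equiv), K2CO3 (1.1 equiv), acetone, rt
Reagents that add atoms: benzyl bromide, BrCc1ccccc1
Why: Williamson etherification; the hydroxyl next to bromine is flanked by the halogen and its phenoxide is the weaker nucleophile, so the remote hydroxyl should be alkylated preferentially, and the regioisomer and the bis-ether would be removed by chromatography.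

Step 6
Reactants: 8 5-(benzyloxy)-2-bromophenol; 9 isoprene
Product: 10 (S)-6-(benzyloxy)-2-(prop-1-en-2-yl)-2,3-dihydrobenzofuran
Conditions: Pd2(dba)3 (2.5 mol %), chiral sulfinamide-phosphine ligand of the TY-Phos type (6 mol %), NaOPh (1.5 equiv), 9 (4 equiv), toluene, 60 °C, sealed tube
Reagents that add atoms: none
Why: Larock-type heteroannulation run as an asymmetric Heck/Tsuji–Trost sequence: oxidative addition of the C–Br bond, insertion of the unsubstituted vinyl end of 9 with the aryl group going to the terminal carbon, and attack of the phenoxide on the internal terminus of the π-allylpalladium, which closes ring D. The two faces of the allyl unit interconvert through its CH2 terminus, so the chiral ligand sets C2 in the C–O bond-forming step.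

Step 7
Reactants: 10 (S)-6-(benzyloxy)-2-(prop-1-en-2-yl)-2,3-dihydrobenzofuran
Product: 11 (S)-2-[6-(benzyloxy)-2,3-dihydrobenzofuran-2-yl]propan-2-ol
Conditions: Co(acac)2 (20 mol %), PhSiH3 (2 equiv), O2 (1 atm), THF, rt
Reagents that add atoms: dioxygen, O=O
Why: Mukaiyama hydration; hydrogen-atom transfer to the 1,1-disubstituted alkene gives the tertiary radical, which is trapped by O2 much faster than it could fragment, and the silane reduces the peroxy intermediate to the Markovnikov alcohol. C2 is adjacent to the radical site but is not involved, so its configuration is kept.

Step 8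
Reactants: 11 (S)-2-[6-(benzyloxy)-2,3-dihydrobenzofuran-2-yl]propan-2-ol
Product: 12 (S)-2-[6-(benzyloxy)-5-bromo-2,3-dihydrobenzofuran-2-yl]propan-2-ol
Conditions: NBS (1.0 equiv), MeCN, 0 °C
Reagents that add atoms: N-bromosuccinimide, O=C1CCC(=O)N1Br
Why: Electrophilic aromatic bromination; C5 is ortho to the benzyloxy group and para to O1, C7 lies between the two oxygens and is hindered, and C4 is meta to both, so substitution should take place at C5.

Step 9
Reactants: 12 (S)-2-[6-(benzyloxy)-5-bromo-2,3-dihydrobenzofuran-2-yl]propan-2-ol
Product: 15 (S)-[6-(benzyloxy)-2-(2-hydroxypropan-2-yl)-2,3-dihydrobenzofuran-5-yl]boronic acid, via dilithio aryl alkoxide 13 (not isolated), via lithium aryltriisopropoxyborate 14 (not isolated)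
Conditions: n-BuLi (2.2 equiv), THF, −78 °C; B(OiPr)3 (3 equiv), −78 → 0 °C; 1 M HCl to pH 5–6
Reagents that add atoms: triisopropyl borate, CC(C)OB(OC(C)C)OC(C)C; water, O
Why: The first equivalent of base deprotonates the tertiary alcohol and the second effects bromine–lithium exchange, which at −78 °C is far faster than deprotonation of the benzylic ether CH2; borylation of the aryllithium and mild hydrolysis give the boronic acid. The work-up is kept only weakly acidic because the electron-rich aryl–boron bond is prone to protodeboronation.

Step 10
Reactants: 6 (R)-tert-butyl[1-(2,2-dimethylchroman-6-yl)-2-iodoethoxy]dimethylsilane; 15 (S)-[6-(benzyloxy)-2-(2-hydroxypropan-2-yl)-2,3-dihydrobenzofuran-5-yl]boronic acid; 16 carbon monoxide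
Product: 17 (S)-1-[(S)-6-(benzyloxy)-2-(2-hydroxypropan-2-yl)-2,3-dihydrobenzofuran-5-yl]-3-[(tert-butyldimethylsilyl)oxy]-3-(2,2-dimethylchroman-6-yl)propan-1-one
Conditions: Pd(PPh3)4 (5 mol %), K2CO3 (2 equiv), 15 (1.5 equiv), CO (45 atm), C6H6/H2O, hν (xenon lamp, Pyrex), rt
Reagents that add atoms: none
Why: Under irradiation Pd(PPh3)4, a zerovalent palladium complex, transfers one electron to the C–I bond of 6 and releases the primary alkyl radical together with a monovalent palladium iodide. At 45 atm the radical should add to 16 much faster than it can undergo a neophyl-type 1,2-shift of the neighbouring aryl group or return to palladium, and a radical, unlike an alkylmetal, has no way to expel the β-silyloxy group. The acyl radical recombines with the monovalent palladium species to an acyl(iodo) complex of divalent palladium, the boronate formed from 15 and carbonate transmetalates, and reductive elimination gives 17 and returns zerovalent palladium. The closest known reaction type is the light-assisted, Pd(PPh3)4-catalysed carbonylative Suzuki-type coupling of unactivated alkyl iodides, CO and arylboronic acids to alkyl aryl ketones. No ring is closed and no stereocenter is formed; the carbinol carbon is β to the radical centre and C2 of ring D is remote, so both configurations are carried through, the carbinol being named S in 17 only because the new CH2C(=O) group ranks below the aryl group whereas CH2I ranked above it. The step needs chemoselectivity for CO capture over direct alkyl–aryl coupling and over aryl migration, which the CO pressure and the primary, unstabilised nature of the radical secure, and for aryl transfer over capture of the acylpalladium by oxygen nucleophiles, which the benzyl ether on the C6 oxygen and the hindrance of the tertiary alcohol secure. The acylpalladium has no β-elimination path, and the biphasic carbonate medium at ambient temperature should be mild enough for the β-silyloxy ketone once formed.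

Step 11
Reactants: 17 (S)-1-[(S)-6-(benzyloxy)-2-(2-hydroxypropan-2-yl)-2,3-dihydrobenzofuran-5-yl]-3-[(tert-butyldimethylsilyl)oxy]-3-(2,2-dimethylchroman-6-yl)propan-1-one
Product: 18 (S)-3-[(tert-butyldimethylsilyl)oxy]-3-(2,2-dimethylchroman-6-yl)-1-[(S)-6-hydroxy-2-(2-hydroxypropan-2-yl)-2,3-dihydrobenzofuran-5-yl]propan-1-one
Conditions: H2 (1 atm), 10% Pd/C, EtOAc, rt
Reagents that add atoms: none
Why: Hydrogenolysis of the aryl benzyl ether; the benzylic carbinol is masked as a silyl ether, which is a poor leaving group for hydrogenolysis, and the electron-rich, hydrogen-bonded aryl ketone is reduced far more slowly than the O-benzyl bond is cleaved in a neutral, aprotic solvent.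

Step 12
Reactants: 18 (S)-3-[(tert-butyldimethylsilyl)oxy]-3-(2,2-dimethylchroman-6-yl)-1-[(S)-6-hydroxy-2-(2-hydroxypropan-2-yl)-2,3-dihydrobenzofuran-5-yl]propan-1-one
Product: 19 (S)-3-(2,2-dimethylchroman-6-yl)-3-hydroxy-1-[(S)-6-hydroxy-2-(2-hydroxypropan-2-yl)-2,3-dihydrobenzofuran-5-yl]propan-1-one
Conditions: HF·pyridine, excess pyridine, THF, 0 °C → rt
Reagents that add atoms: none
Why: Fluoride-mediated cleavage of the Si–O bond under buffered, weakly acidic conditions; the medium is neither basic enough for retro-aldol cleavage or β-elimination nor acidic enough to ionise the benzylic carbinol, and the C–O bond of the stereocenter is not broken.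

## Compound list

1 | 2,2-dimethylchroman | CC1(C)CCc2ccccc2O1 | starting material
2 | chloroacetyl chloride | ClCC(=O)Cl | starting material
3 | 2-chloro-1-(2,2-dimethylchroman-6-yl)ethan-1-one | CC1(C)CCc2cc(C(=O)CCl)ccc2O1 | intermediate
4 | (R)-2-chloro-1-(2,2-dimethylchroman-6-yl)ethan-1-ol | CC1(C)CCc2cc([C@@H](O)CCl)ccc2O1 | intermediate
5 | (R)-tert-butyl[2-chloro-1-(2,2-dimethylchroman-6-yl)ethoxy]dimethylsilane | CC1(C)CCc2cc([C@@H](O[Si](C)(C)C(C)(C)C)CCl)ccc2O1 | intermediate
6 | (R)-tert-butyl[1-(2,2-dimethylchroman-6-yl)-2-iodoethoxy]dimethylsilane | CC1(C)CCc2cc([C@@H](O[Si](C)(C)C(C)(C)C)CI)ccc2O1 | intermediate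
7 | 4-bromoresorcinol | Oc1ccc(Br)c(O)c1 | starting material
8 | 5-(benzyloxy)-2-bromophenol | Oc1cc(OCc2ccccc2)ccc1Br | intermediate
9 | isoprene | C=CC(C)=C | starting material
10 | (S)-6-(benzyloxy)-2-(prop-1-en-2-yl)-2,3-dihydrobenzofuran | c1cc2c(cc1OCc1ccccc1)O[C@H](C(C)=C)C2 | intermediate
11 | (S)-2-[6-(benzyloxy)-2,3-dihydrobenzofuran-2-yl]propan-2-ol | c1cc2c(cc1OCc1ccccc1)O[C@H](C(C)(C)O)C2 | intermediate
12 | (S)-2-[6-(benzyloxy)-5-bromo-2,3-dihydrobenzofuran-2-yl]propan-2-ol | Brc1cc2c(cc1OCc1ccccc1)O[C@H](C(C)(C)O)C2 | intermediate
13 | lithium (S)-2-[6-(benzyloxy)-5-lithio-2,3-dihydrobenzofuran-2-yl]propan-2-olate | [Li]c1cc2c(cc1OCc1ccccc1)O[C@H](C(C)(C)O[Li])C2 | intermediate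
14 | lithium triisopropoxy borate of the C5 aryl group of 13, alkoxide form | CC(C)O[B-](OC(C)C)(OC(C)C)c1cc2c(cc1OCc1ccccc1)O[C@H](C(C)(C)O[Li])C2.[Li+] | intermediate
15 | (S)-[6-(benzyloxy)-2-(2-hydroxypropan-2-yl)-2,3-dihydrobenzofuran-5-yl]boronic acid | OB(O)c1cc2c(cc1OCc1ccccc1)O[C@H](C(C)(C)O)C2 | intermediate
16 | carbon monoxide | [C-]#[O+] | starting material
17 | (S)-1-[(S)-6-(benzyloxy)-2-(2-hydroxypropan-2-yl)-2,3-dihydrobenzofuran-5-yl]-3-[(tert-butyldimethylsilyl)oxy]-3-(2,2-dimethylchroman-6-yl)propan-1-one | CC1(C)CCc2cc([C@@H](O[Si](C)(C)C(C)(C)C)CC(=O)c3cc4c(cc3OCc5ccccc5)O[C@H](C(C)(C)O)C4)ccc2O1 | intermediate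
18 | (S)-3-[(tert-butyldimethylsilyl)oxy]-3-(2,2-dimethylchroman-6-yl)-1-[(S)-6-hydroxy-2-(2-hydroxypropan-2-yl)-2,3-dihydrobenzofuran-5-yl]propan-1-one | CC1(C)CCc2cc([C@@H](O[Si](C)(C)C(C)(C)C)CC(=O)c3cc4c(cc3O)O[C@H](C(C)(C)O)C4)ccc2O1 | intermediate
19 | (S)-3-(2,2-dimethylchroman-6-yl)-3-hydroxy-1-[(S)-6-hydroxy-2-(2-hydroxypropan-2-yl)-2,3-dihydrobenzofuran-5-yl]propan-1-one | CC1(C)CCc2cc([C@@H](O)CC(=O)c3cc4c(cc3O)O[C@H](C(C)(C)O)C4)ccc2O1 | target

## Step count and risk

Total step count: 12. Longest linear sequence: 8 steps (steps 5 to 12); the iodide branch, steps 1 to 4, joins at step 10.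

Least certain steps:

**Step 10 (key step).** The most likely failure is slow transmetalation of the ortho-substituted, electron-rich arylboron species. The acylpalladium would then be diverted to the carboxylic acid by hydroxide while 15 is lost by protodeboronation. Two further risks are light-induced hydrogen abstraction from the benzyloxy CH2 by the excited ketone of the product on long irradiation, and base-induced β-elimination of the silyloxy group.

Fallback: the two bonds are made one after the other. Iodide 6 is carbonylated under the same light and Pd(PPh3)4 regime, but with N,O-dimethylhydroxylamine hydrochloride and K2CO3 in place of 15. This should give the Weinreb amide (S)-3-[(tert-butyldimethylsilyl)oxy]-3-(2,2-dimethylchroman-6-yl)-N-methoxy-N-methylpropanamide F1. An amine captures the acyl intermediate directly, so no transmetalation is involved and no aryl ketone is present under the lamp. The dilithio species 13, generated from 12 as in step 9, is then added to F1 in THF at −78 °C, and aqueous work-up of the chelated adduct gives 17. The fallback sets out from 6 and 12 and comes back to the route at 17.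

**Step 6.** The likely failures are poor enantiofacial control in the C–O bond-forming step with this electron-rich bromophenol, and insertion at the methyl-bearing end of the diene, which would give the 2-methyl-2-vinyl isomer.

Fallback: the stereocenter is set by epoxidation instead. Bromophenol 8 is treated with n-BuLi (2.2 equiv, Et2O, −78 → 0 °C) and then with prenyl bromide in the presence of catalytic CuBr·SMe2, which should give 5-(benzyloxy)-2-(3-methylbut-2-en-1-yl)phenol F2. Silylation (TBSCl, imidazole) gives tert-butyl[5-(benzyloxy)-2-(3-methylbut-2-en-1-yl)phenoxy]dimethylsilane F3. Shi epoxidation with the D-fructose-derived ketone and KHSO5 (as the triple salt 2KHSO5·KHSO4·K2SO4, buffered with K2CO3) should give (R)-tert-butyl{5-(benzyloxy)-2-[(3,3-dimethyloxiran-2-yl)methyl]phenoxy}dimethylsilane F4. Bu4NF in THF then frees the phenoxide, which opens the epoxide in the 5-exo mode at the secondary carbon with inversion and gives 11 directly. The fallback sets out from 8 and comes back at 11, bypassing 10 and step 7.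

**Step 5.** The likely failure is poor site selectivity: alkylation at the hydroxyl next to bromine or at both hydroxyls, giving mixtures that are hard to separate.

Fallback: the bromine is introduced on a phenol that already carries the benzyl group. Purchased 3-(benzyloxy)phenol F5 is brominated with NBS and catalytic i-Pr2NH in CH2Cl2 at 0 °C, an amine-mediated ortho-selective bromination. Of the two positions ortho to the hydroxyl, the one para to the benzyloxy group is open, while the other is flanked by both oxygens, so 8 should result. The fallback does not use 7; it sets out from F5 and comes back at 8.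

**Step 12.** The likely failure is loss of water across the β-hydroxy ketone, or ionisation at the para-alkoxybenzylic carbinol, during the long exposure to acidic fluoride that a secondary TBS ether needs.

Fallback: the carbinol is carried as a more labile silyl ether from the start of the branch.
- Chlorohydrin 4 is silylated with triethylsilyl chloride and imidazole to (R)-[2-chloro-1-(2,2-dimethylchroman-6-yl)ethoxy]triethylsilane F6.
- Exchange with NaI as in step 4 gives (R)-[1-(2,2-dimethylchroman-6-yl)-2-iodoethoxy]triethylsilane F7.
- The coupling of step 10 with 15 and 16 gives (S)-1-[(S)-6-(benzyloxy)-2-(2-hydroxypropan-2-yl)-2,3-dihydrobenzofuran-5-yl]-3-(2,2-dimethylchroman-6-yl)-3-[(triethylsilyl)oxy]propan-1-one F8.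
- Hydrogenolysis as in step 11 gives (S)-3-(2,2-dimethylchroman-6-yl)-1-[(S)-6-hydroxy-2-(2-hydroxypropan-2-yl)-2,3-dihydrobenzofuran-5-yl]-3-[(triethylsilyl)oxy]propan-1-one F9.
- The triethylsilyl ether is cleaved in AcOH/THF/H2O at room temperature to give 19.

The fallback sets out from 4 and comes back at 19.

## Further compounds

F1 | step 10 | (S)-3-[(tert-butyldimethylsilyl)oxy]-3-(2,2-dimethylchroman-6-yl)-N-methoxy-N-methylpropanamide | CC1(C)CCc2cc([C@@H](O[Si](C)(C)C(C)(C)C)CC(=O)N(C)OC)ccc2O1
F2 | step 6 | 5-(benzyloxy)-2-(3-methylbut-2-en-1-yl)phenol | CC(C)=CCc1ccc(OCc2ccccc2)cc1O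
F3 | step 6 | tert-butyl[5-(benzyloxy)-2-(3-methylbut-2-en-1-yl)phenoxy]dimethylsilane | CC(C)=CCc1ccc(OCc2ccccc2)cc1O[Si](C)(C)C(C)(C)C
F4 | step 6 | (R)-tert-butyl{5-(benzyloxy)-2-[(3,3-dimethyloxiran-2-yl)methyl]phenoxy}dimethylsilane | CC1(C)O[C@@H]1Cc1ccc(OCc2ccccc2)cc1O[Si](C)(C)C(C)(C)C
F5 | step 5 | 3-(benzyloxy)phenol | Oc1cccc(OCc2ccccc2)c1
F6 | step 12 | (R)-[2-chloro-1-(2,2-dimethylchroman-6-yl)ethoxy]triethylsilane | CC1(C)CCc2cc([C@@H](O[Si](CC)(CC)CC)CCl)ccc2O1
F7 | step 12 | (R)-[1-(2,2-dimethylchroman-6-yl)-2-iodoethoxy]triethylsilane | CC1(C)CCc2cc([C@@H](O[Si](CC)(CC)CC)CI)ccc2O1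
F8 | step 12 | (S)-1-[(S)-6-(benzyloxy)-2-(2-hydroxypropan-2-yl)-2,3-dihydrobenzofuran-5-yl]-3-(2,2-dimethylchroman-6-yl)-3-[(triethylsilyl)oxy]propan-1-one | CC1(C)CCc2cc([C@@H](O[Si](CC)(CC)CC)CC(=O)c3cc4c(cc3OCc5ccccc5)O[C@H](C(C)(C)O)C4)ccc2O1
F9 | step 12 | (S)-3-(2,2-dimethylchroman-6-yl)-1-[(S)-6-hydroxy-2-(2-hydroxypropan-2-yl)-2,3-dihydrobenzofuran-5-yl]-3-[(triethylsilyl)oxy]propan-1-one | CC1(C)CCc2cc([C@@H](O[Si](CC)(CC)CC)CC(=O)c3cc4c(cc3O)O[C@H](C(C)(C)O)C4)ccc2O1
A1 | alternative 1 | (S)-6-benzyloxy-2-(2-hydroxypropan-2-yl)-2,3-dihydrobenzofuran, identical with 11 | c1ccccc1COc1ccc2c(c1)O[C@H](C(C)(C)O)C2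
A2 | alternative 1 | (S)-1-[4-(benzyloxy)phenyl]-3-methylbutane-2,3-diol | O[C@H](C(C)(C)O)Cc1ccc(OCc2ccccc2)cc1
A3 | alternative 1 | L-tyrosine | N[C@@H](Cc1ccc(O)cc1)C(=O)O
A4 | alternative 2 | (S)-3-[(tert-butyldimethylsilyl)oxy]-3-(2,2-dimethylchroman-6-yl)-1-[(S)-6-hydroxy-2-(prop-1-en-2-yl)-2,3-dihydrobenzofuran-5-yl]propan-1-one | CC1(C)CCc2cc([C@@H](O[Si](C)(C)C(C)(C)C)CC(=O)c3cc4c(cc3O)O[C@H](C(C)=C)C4)ccc2O1
A5 | alternative 2 | (S)-1-(5-bromo-2,4-dihydroxyphenyl)-3-[(tert-butyldimethylsilyl)oxy]-3-(2,2-dimethylchroman-6-yl)propan-1-one | CC1(C)CCc2cc([C@@H](O[Si](C)(C)C(C)(C)C)CC(=O)c3cc(Br)c(O)cc3O)ccc2O1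
A6 | alternative 3 | (S)-3-[(tert-butyldimethylsilyl)oxy]-3-(2,2-dimethylchroman-6-yl)-1-{(S)-6-hydroxy-2-[2-(triethylsilyloxy)propan-2-yl]-2,3-dihydrobenzofuran-5-yl}propan-1-one | CC1(C)CCc2cc([C@@H](O[Si](C)(C)C(C)(C)C)CC(=O)c3cc4c(cc3O)O[C@H](C(C)(C)O[Si](CC)(CC)CC)C4)ccc2O1
A7 | alternative 3 | (S)-5-[2,2-bis(trimethylsilyloxy)vinyl]-2-[2-(triethylsilyloxy)propan-2-yl]-2,3-dihydrofuran | C[Si](C)(C)OC(O[Si](C)(C)C)=CC1=CC[C@@H](C(C)(C)O[Si](CC)(CC)CC)O1
A8 | alternative 3 | (S)-5-[(tert-butyldimethylsilyl)oxy]-5-(2,2-dimethylchroman-6-yl)pent-1-yn-3-one | CC1(C)CCc2cc([C@@H](O[Si](C)(C)C(C)(C)C)CC(=O)C#C)ccc2O1
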